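Numbering follows the caryophyllane skeleton: C1 and C9 are the ring-fusion carbons, C2 to C8 complete the nine-membered ring (C4–C5 carry the epoxide, C8 the exocyclic methylidene), C10 and C11 complete the cyclobutane, C12 to C15 are the side chain.
Retrosynthesis: the oxirane C–O bonds are cut first (to a Z C4=C5 alkene), then C8=CH2 (to a C8 ketone). Because C8 sits γ,δ to that masked Z alkene inside the nine-membered ring, the C6–C7 bond is then cut by a retro-Claisen step that ties oxygen between C8 and C4, which gives a cyclobutane-fused 2-methylidene-7-vinyloxepane.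
Further cuts: enol ether back to a lactone carbonyl, C11–C12 (radical conjugate addition; the C11 methyl comes from a methylidenecyclobutane), the lactone C8–O bond, C4–C5 (vinyl Grignard) and C1–C2 (Michael addition to methyl vinyl ketone), ending at a 3-substituted cyclobutanone.
Forward ring order: the four-membered ring is purchased, the seven-membered lactone is closed onto it, the nine-membered carbocycle arises from the seven-membered ether by [3,3] ring expansion, and the oxirane is closed last.
Stereochemistry: C9 from chiral-lithium-amide desymmetrisation, C1 from Michael addition trans to C9, C11 from radical addition anti to the C1–C2 bond, C14 from oxazaborolidine-catalysed reduction, the Z alkene from the ring-constrained Claisen transition state, and C4/C5 from syn oxygen transfer by a chiral dioxirane.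

Key step: step 15

Assumption: the hands of the two chiral reagents are assigned by analogy (the (R,R)-lithium amide from the sense known for 4-substituted cyclohexanones, the L-series dioxirane precursor from the spiro transition-state model for trisubstituted alkenes); each would be confirmed by correlation and the opposite hand used if required.

Step 1
Reactants: 1 3-(benzyloxymethyl)cyclobutan-1-one
Product: 3 (S)-3-(benzyloxymethyl)-1-(trimethylsilyloxy)cyclobut-1-ene, via lithium enolate 2 (not isolated)
Conditions: (R,R)-bis(1-phenylethyl)amine, n-BuLi, THF, −78 °C; then TMSCl and 1 at −100 °C (internal quench)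
Reagents that add atoms: chlorotrimethylsilane, C[Si](C)(C)Cl
Why: Enantioselective deprotonation with a C2-symmetric chiral lithium amide removes one of the two enantiotopic α-protons of the achiral ketone and the enolate is silylated in situ, which fixes C9; this desymmetrisation is established for 3-substituted cyclobutanones.

Step 2
Reactants: 3 (S)-3-(benzyloxymethyl)-1-(trimethylsilyloxy)cyclobut-1-ene; 4 methyl vinyl ketone
Product: 5 (2R,3S)-3-(benzyloxymethyl)-2-(3-oxobutyl)cyclobutan-1-one (2,3-trans)
Conditions: TiCl4, CH2Cl2, −78 °C; aq. NaHCO3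
Reagents that add atoms: none
Why: In this Mukaiyama–Michael addition the TiCl4-activated enone is attacked by the enol-silane carbon from the ring face opposite the neighbouring benzyloxymethyl group, so the C1–C2 bond forms trans to the C9 substituent (substrate control, and also the thermodynamic arrangement at this epimerisable α-carbon).

Step 3
Reactants: 5 (2R,3S)-3-(benzyloxymethyl)-2-(3-oxobutyl)cyclobutan-1-one
Product: 6 (2R,3S)-3-(hydroxymethyl)-2-(3-oxobutyl)cyclobutan-1-one
Conditions: H2 (1 atm), Pd/C, EtOAc, rt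
Reagents that add atoms: none
Why: Catalytic hydrogenolysis of the benzyl ether is placed here because no alkene is present yet and neither ketone is reduced over Pd/C at one atmosphere.

Step 4
Reactants: 6 (2R,3S)-3-(hydroxymethyl)-2-(3-oxobutyl)cyclobutan-1-one
Product: 7 4-[(1R,2S)-2-(hydroxymethyl)-4-methylidenecyclobutyl]butan-2-one
Conditions: Ph3PCH3Br, KOtBu, THF, 0 °C; ylide (1.1 equiv) added slowly to 6 at −78 °C, then −20 °C
Reagents that add atoms: methyltriphenylphosphonium bromide (as its ylide), C[P+](c1ccccc1)(c1ccccc1)c1ccccc1.[Br-]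
Why: In this Wittig methylenation the strained ring ketone is aldehyde-like toward phosphorus ylides (rehybridisation relieves angle strain, and cyclobutanones condense even with ester-stabilised ylides that leave methyl ketones alone), so about one equivalent of Ph3P=CH2 at low temperature should olefinate only the cyclobutanone, and any epimerisation at C1 would return the favoured trans isomer.

Step 5
Reactants: 7 4-[(1R,2S)-2-(hydroxymethyl)-4-methylidenecyclobutyl]butan-2-one; 8 vinylmagnesium bromide
Product: 9 5-[(1R,2S)-2-(hydroxymethyl)-4-methylidenecyclobutyl]-3-methylpent-1-en-3-ol (both C3 epimers of the chain, i.e. both C4 epimers in skeleton numbering)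
Conditions: CH2=CHMgBr (3 equiv), THF, −78 to 0 °C; aq. NH4Cl
Reagents that add atoms: none
Why: Grignard 1,2-addition to the only remaining carbonyl (the first equivalent deprotonates the primary hydroxyl) gives the tertiary allylic alcohol; the new C4 centre is uncontrolled, which is harmless because step 15 destroys it.

Step 6
Reactants: 9 5-[(1R,2S)-2-(hydroxymethyl)-4-methylidenecyclobutyl]-3-methylpent-1-en-3-ol
Product: 11 (1S,2R)-2-(3-hydroxy-3-methylpent-4-en-1-yl)-3-methylidenecyclobutane-1-carboxylic acid, via hydroxy aldehyde 10 (not isolated)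
Conditions: TEMPO (20 mol %), PhI(OAc)2 (2.2 equiv), MeCN/H2O, rt
Reagents that add atoms: water, O
Why: Nitroxyl-catalysed oxidation with PhI(OAc)2 in aqueous acetonitrile takes the primary alcohol through the aldehyde hydrate to the acid while the tertiary alcohol and both alkenes are left untouched, and C9 already has the more stable trans arrangement.

Step 7
Reactants: 11 (1S,2R)-2-(3-hydroxy-3-methylpent-4-en-1-yl)-3-methylidenecyclobutane-1-carboxylic acid
Product: 13 trans-fused (1S,7R)-4-ethenyl-4-methyl-8-methylidene-3-oxabicyclo[5.2.0]nonan-2-one (both C4 epimers), via mixed anhydride 12 (not isolated)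
Conditions: 2,4,6-Cl3C6H2COCl, Et3N, THF, rt; then slow addition to DMAP, toluene, 90 °C (about 2 mM)
Reagents that add atoms: none
Why: In this Yamaguchi lactonisation DMAP converts the mixed anhydride into an acylpyridinium ion that the tertiary allylic hydroxyl captures intramolecularly under high dilution, seven-membered closure being helped by the fully substituted carbinol carbon and the fixed trans disposition of the two arms on the cyclobutane, while the basic medium keeps the allylic alcohol from ionising.

Step 8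
Reactants: 14 3-hydroxy-3-methylbutan-2-one
Product: 15 3-methyl-3-(triethylsilyloxy)butan-2-one
Conditions: TESOTf, 2,6-lutidine, CH2Cl2, 0 °C
Reagents that add atoms: triethylsilyl trifluoromethanesulfonate, CC[Si](CC)(CC)OS(=O)(=O)C(F)(F)F
Why: Silylation with a silyl triflate and a hindered pyridine base is the standard way to protect a tertiary alcohol and masks the hydroxyl before enolate chemistry.

Step 9
Reactants: 15 3-methyl-3-(triethylsilyloxy)butan-2-one
Product: 17 1-(dimethylamino)-4-methyl-4-(triethylsilyloxy)pentan-3-one, via lithium enolate 16 (not isolated)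
Conditions: LiN(iPr)2, THF, −78 °C; then CH2=NMe2+ I−, −78 °C to rt
Reagents that add atoms: N,N-dimethylmethyleneiminium iodide (Eschenmoser's salt), C=[N+](C)C.[I-]
Why: In this Mannich aminomethylation deprotonation can occur only at the methyl group (the other α-carbon is quaternary) and the lithium enolate is alkylated by the preformed iminium salt.

Step 10
Reactants: 17 1-(dimethylamino)-4-methyl-4-(triethylsilyloxy)pentan-3-one
Product: 19 4-methyl-4-(triethylsilyloxy)pent-1-en-3-one, via ammonium iodide 18 (not isolated)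
Conditions: MeI, Et2O, rt; then aq. NaHCO3/CH2Cl2, rt
Reagents that add atoms: none
Why: Quaternisation followed by E1cB loss of trimethylamine from the β-ammonio ketone (Mannich-base elimination) unveils the vinyl ketone under mild base that leaves the silyl ether intact.

Step 11
Reactants: 13 trans-fused (1S,7R)-4-ethenyl-4-methyl-8-methylidene-3-oxabicyclo[5.2.0]nonan-2-one; 19 4-methyl-4-(triethylsilyloxy)pent-1-en-3-one
Product: 20 (1S,7R,8R)-4-ethenyl-4,8-dimethyl-8-[4-methyl-3-oxo-4-(triethylsilyloxy)pentyl]-3-oxabicyclo[5.2.0]nonan-2-one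
Conditions: Fe(acac)3 (30 mol %), PhSiH3, 19 (3 equiv), EtOH/(CH2OH)2, 60 °C
Reagents that add atoms: none
Why: In this hydrogen-atom-transfer Giese coupling an iron hydride formed from Fe(acac)3 and PhSiH3 delivers a hydrogen atom to the terminal carbon of the 1,1-disubstituted alkene (faster than to the hindered monosubstituted vinyl group), and the tertiary cyclobutyl radical, which cannot ring-open, adds to the enone on the face anti to the adjacent C1–C2 bond, setting C11 with the new methyl cis and the new chain trans to that bond.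

Step 12
Reactants: 20 (1S,7R,8R)-4-ethenyl-4,8-dimethyl-8-[4-methyl-3-oxo-4-(triethylsilyloxy)pentyl]-3-oxabicyclo[5.2.0]nonan-2-one
Product: 21 (1S,7R,8R)-4-ethenyl-8-[(3R)-3-hydroxy-4-methyl-4-(triethylsilyloxy)pentyl]-4,8-dimethyl-3-oxabicyclo[5.2.0]nonan-2-one
Conditions: (S)-2-methyl-CBS-oxazaborolidine (20 mol %), catecholborane, toluene, −78 to −40 °C; MeOH, then pH 7 buffer
Reagents that add atoms: none
Why: In this Corey–Bakshi–Shibata reduction the (S)-oxazaborolidine distinguishes the bulky C(CH3)2OSiEt3 group from the CH2 chain and delivers hydride to give the (R)-carbinol at C14 under catalyst control, while catecholborane at low temperature neither hydroborates the vinyl group nor reduces the lactone.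

Step 13
Reactants: 21 (1S,7R,8R)-4-ethenyl-8-[(3R)-3-hydroxy-4-methyl-4-(triethylsilyloxy)pentyl]-4,8-dimethyl-3-oxabicyclo[5.2.0]nonan-2-one
Product: 22 (1S,7R,8R)-4-ethenyl-4,8-dimethyl-8-[(3R)-4-methyl-3,4-bis(triethylsilyloxy)pentyl]-3-oxabicyclo[5.2.0]nonan-2-one
Conditions: TESOTf, 2,6-lutidine, CH2Cl2, −78 to 0 °C
Reagents that add atoms: triethylsilyl trifluoromethanesulfonate, CC[Si](CC)(CC)OS(=O)(=O)C(F)(F)F
Why: Silyl ether formation protects the secondary alcohol against the titanium reagent of the next step and the ylide used later.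

Step 14
Reactants: 22 (1S,7R,8R)-4-ethenyl-4,8-dimethyl-8-[(3R)-4-methyl-3,4-bis(triethylsilyloxy)pentyl]-3-oxabicyclo[5.2.0]nonan-2-one
Product: 23 (1S,7R,8R)-4-ethenyl-4,8-dimethyl-2-methylidene-8-[(3R)-4-methyl-3,4-bis(triethylsilyloxy)pentyl]-3-oxabicyclo[5.2.0]nonane
Conditions: Cp2TiMe2 (3 equiv), toluene, 70 °C, dark; filtration through basic alumina
Reagents that add atoms: dimethyltitanocene Cp2TiMe2, C[Ti](C)(C1C=CC=C1)C1C=CC=C1
Why: Petasis methylenation (carbonyl olefination by the titanium methylidene formed thermally from Cp2TiMe2) turns the lactone carbonyl into the exocyclic enol ether without acid, which the sensitive allyl vinyl ether and the silyl ethers tolerate.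

Step 15
Reactants: 23 (1S,7R,8R)-4-ethenyl-4,8-dimethyl-2-methylidene-8-[(3R)-4-methyl-3,4-bis(triethylsilyloxy)pentyl]-3-oxabicyclo[5.2.0]nonane
Product: 24 (1R,4Z,9S,11R)-4,11-dimethyl-11-[(3R)-4-methyl-3,4-bis(triethylsilyloxy)pentyl]bicyclo[7.2.0]undec-4-en-8-one
Conditions: degassed xylene with a trace of Et3N, base-washed sealed tube, 175 °C
Reagents that add atoms: none
Why: The allyl vinyl ether held in the oxepane (C7H2=C8–O–C4–C5H=C6H2) undergoes a concerted suprafacial [3,3]-sigmatropic Claisen shift in which the C6–C7 bond forms while the O–C4 bond breaks, and formation of the C8 carbonyl drives it. The closest known reaction type is the Claisen ring expansion of 2-methylidene cyclic ethers that carry a vinyl group on the carbon next to oxygen, which gives medium-ring cycloalkenones; here it is applied to a seven-membered ether fused to a cyclobutane. The nine-membered carbocycle is closed by three-atom enlargement of the seven-membered ring through a six-membered cyclic transition state, with the four-membered ring as a bystander, so no end-to-end medium-ring cyclisation with its entropic and transannular cost is involved. No stereocentre is created: C4 becomes trigonal, so both epimers of 23 give the same product, and C1, C9, C11 and C14 are not touched. The selectivity needed is Z geometry at C4=C5, and it is secured because C4 and C8 are tied together by the short C3–C2–C1–C9 chain, which forces the C4–C3 bond into the pseudo-axial site of the six-membered array and so places C3 and C6 on the same side of the new double bond. Should any C9 epimer appear under the thermal conditions, brief base treatment would return the more stable trans ring fusion.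

Step 16
Reactants: 24 (1R,4Z,9S,11R)-4,11-dimethyl-11-[(3R)-4-methyl-3,4-bis(triethylsilyloxy)pentyl]bicyclo[7.2.0]undec-4-en-8-one
Product: 25 (1R,4Z,9S,11R)-4,11-dimethyl-8-methylidene-11-[(3R)-4-methyl-3,4-bis(triethylsilyloxy)pentyl]bicyclo[7.2.0]undec-4-ene
Conditions: Ph3PCH3Br, KOtBu, toluene, 0 to 60 °C
Reagents that add atoms: methyltriphenylphosphonium bromide (as its ylide), C[P+](c1ccccc1)(c1ccccc1)c1ccccc1.[Br-]
Why: Wittig methylenation with the unhindered ylide installs the C8 methylidene, and the basic medium can only move C9 toward the more stable trans fusion.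

Step 17
Reactants: 25 (1R,4Z,9S,11R)-4,11-dimethyl-8-methylidene-11-[(3R)-4-methyl-3,4-bis(triethylsilyloxy)pentyl]bicyclo[7.2.0]undec-4-ene
Product: 26 (3R)-5-[(1R,4Z,9S,11R)-4,11-dimethyl-8-methylidenebicyclo[7.2.0]undec-4-en-11-yl]-2-methylpentane-2,3-diol
Conditions: Bu4NF, THF, rt to 45 °C
Reagents that add atoms: none
Why: Fluoride-mediated desilylation removes both triethylsilyl ethers without acid, which matters because the diene of the nine-membered ring is prone to acid-induced transannular cyclisation.

Step 18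
Reactants: 26 (3R)-5-[(1R,4Z,9S,11R)-4,11-dimethyl-8-methylidenebicyclo[7.2.0]undec-4-en-11-yl]-2-methylpentane-2,3-diol
Product: 27 (3R)-1-[(1R,4Z,9S,11R)-4,11-dimethyl-8-methylidenebicyclo[7.2.0]undec-4-en-11-yl]-4-hydroxy-4-methylpentan-3-yl acetate
Conditions: Ac2O, pyridine, DMAP (cat.), CH2Cl2, 0 °C to rt
Reagents that add atoms: acetic anhydride, CC(=O)OC(C)=O
Why: DMAP-catalysed acetylation is selective for the secondary C14 hydroxyl because the neighbouring tertiary hydroxyl is too hindered to be acylated under these conditions.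

Step 19
Reactants: 27 (3R)-1-[(1R,4Z,9S,11R)-4,11-dimethyl-8-methylidenebicyclo[7.2.0]undec-4-en-11-yl]-4-hydroxy-4-methylpentan-3-yl acetate
Product: 28 (3R)-1-[(1R,4R,5S,9S,11R)-4,5-epoxy-4,11-dimethyl-8-methylidenebicyclo[7.2.0]undecan-11-yl]-4-hydroxy-4-methylpentan-3-yl acetate (CNP0157071.2)
Conditions: 1,2:4,5-di-O-isopropylidene-β-L-erythro-2,3-hexodiulo-2,6-pyranose (L-series Shi ketone, 30 mol %), Oxone (KHSO5), K2CO3, Bu4NHSO4, MeCN/CH2(OMe)2/aq. buffer pH 10.5, 0 °C
Reagents that add atoms: potassium peroxymonosulfate KHSO5 (Oxone), [K+].[O-]S(=O)(=O)OO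
Why: In this Shi epoxidation the chiral dioxirane transfers oxygen syn to one face of the electron-rich trisubstituted Z alkene in preference to the 1,1-disubstituted exocyclic alkene, so the cis relationship of C3 and C6 on the oxirane follows from the alkene geometry and the (4R,5S) face from the catalyst hand predicted by the spiro transition-state model.

Compound list
1 | 3-(benzyloxymethyl)cyclobutan-1-one | O=C1CC(COCc2ccccc2)C1 | starting material
2 | lithium (S)-3-(benzyloxymethyl)cyclobut-1-en-1-olate | [Li]OC1=C[C@@H](COCc2ccccc2)C1 | intermediate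
3 | (S)-3-(benzyloxymethyl)-1-(trimethylsilyloxy)cyclobut-1-ene | C[Si](C)(C)OC1=C[C@@H](COCc2ccccc2)C1 | intermediate
4 | methyl vinyl ketone (but-3-en-2-one) | CC(=O)C=C | starting material
5 | (2R,3S)-3-(benzyloxymethyl)-2-(3-oxobutyl)cyclobutan-1-one | CC(=O)CC[C@@H]1[C@@H](COCc2ccccc2)CC1=O | intermediate
6 | (2R,3S)-3-(hydroxymethyl)-2-(3-oxobutyl)cyclobutan-1-one | CC(=O)CC[C@@H]1[C@@H](CO)CC1=O | intermediate
7 | 4-[(1R,2S)-2-(hydroxymethyl)-4-methylidenecyclobutyl]butan-2-one | CC(=O)CC[C@@H]1[C@@H](CO)CC1=C | intermediate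
8 | vinylmagnesium bromide | C=C[Mg]Br | starting material
9 | 5-[(1R,2S)-2-(hydroxymethyl)-4-methylidenecyclobutyl]-3-methylpent-1-en-3-ol (both carbinol epimers) | C=CC(C)(O)CC[C@@H]1[C@@H](CO)CC1=C | intermediate
10 | (1S,2R)-2-(3-hydroxy-3-methylpent-4-en-1-yl)-3-methylidenecyclobutane-1-carbaldehyde | C=CC(C)(O)CC[C@@H]1[C@@H](C=O)CC1=C | intermediate
11 | (1S,2R)-2-(3-hydroxy-3-methylpent-4-en-1-yl)-3-methylidenecyclobutane-1-carboxylic acid | C=CC(C)(O)CC[C@@H]1[C@@H](C(=O)O)CC1=C | intermediate
12 | mixed anhydride of 11 with 2,4,6-trichlorobenzoic acid | C=CC(C)(O)CC[C@@H]1[C@@H](C(=O)OC(=O)c2c(Cl)cc(Cl)cc2Cl)CC1=C | intermediate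
13 | trans-fused (1S,7R)-4-ethenyl-4-methyl-8-methylidene-3-oxabicyclo[5.2.0]nonan-2-one (both C4 epimers) | C=CC1(C)CC[C@@H]2[C@H](CC2=C)C(=O)O1 | intermediate
14 | 3-hydroxy-3-methylbutan-2-one | CC(=O)C(C)(C)O | starting material
15 | 3-methyl-3-(triethylsilyloxy)butan-2-one | CC(=O)C(C)(C)O[Si](CC)(CC)CC | intermediate
16 | lithium 3-methyl-3-(triethylsilyloxy)but-1-en-2-olate | [Li]OC(=C)C(C)(C)O[Si](CC)(CC)CC | intermediate
17 | 1-(dimethylamino)-4-methyl-4-(triethylsilyloxy)pentan-3-one | CN(C)CCC(=O)C(C)(C)O[Si](CC)(CC)CC | intermediate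
18 | trimethyl[4-methyl-3-oxo-4-(triethylsilyloxy)pentyl]ammonium iodide | C[N+](C)(C)CCC(=O)C(C)(C)O[Si](CC)(CC)CC.[I-] | intermediate
19 | 4-methyl-4-(triethylsilyloxy)pent-1-en-3-one | C=CC(=O)C(C)(C)O[Si](CC)(CC)CC | intermediate
20 | (1S,7R,8R)-4-ethenyl-4,8-dimethyl-8-[4-methyl-3-oxo-4-(triethylsilyloxy)pentyl]-3-oxabicyclo[5.2.0]nonan-2-one (both C4 epimers) | C=CC1(C)CC[C@@H]2[C@H](C[C@@]2(C)CCC(=O)C(C)(C)O[Si](CC)(CC)CC)C(=O)O1 | intermediate
21 | (1S,7R,8R)-4-ethenyl-8-[(3R)-3-hydroxy-4-methyl-4-(triethylsilyloxy)pentyl]-4,8-dimethyl-3-oxabicyclo[5.2.0]nonan-2-one (both C4 epimers) | C=CC1(C)CC[C@@H]2[C@H](C[C@@]2(C)CC[C@@H](O)C(C)(C)O[Si](CC)(CC)CC)C(=O)O1 | intermediate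
22 | (1S,7R,8R)-4-ethenyl-4,8-dimethyl-8-[(3R)-4-methyl-3,4-bis(triethylsilyloxy)pentyl]-3-oxabicyclo[5.2.0]nonan-2-one (both C4 epimers) | C=CC1(C)CC[C@@H]2[C@H](C[C@@]2(C)CC[C@@H](O[Si](CC)(CC)CC)C(C)(C)O[Si](CC)(CC)CC)C(=O)O1 | intermediate
23 | (1S,7R,8R)-4-ethenyl-4,8-dimethyl-2-methylidene-8-[(3R)-4-methyl-3,4-bis(triethylsilyloxy)pentyl]-3-oxabicyclo[5.2.0]nonane (both C4 epimers) | C=CC1(C)CC[C@@H]2[C@H](C[C@@]2(C)CC[C@@H](O[Si](CC)(CC)CC)C(C)(C)O[Si](CC)(CC)CC)C(=C)O1 | intermediate
24 | (1R,4Z,9S,11R)-4,11-dimethyl-11-[(3R)-4-methyl-3,4-bis(triethylsilyloxy)pentyl]bicyclo[7.2.0]undec-4-en-8-one (trans-fused) | O=C1CC/C=C(C)\CC[C@@H]2[C@@H]1C[C@@]2(C)CC[C@@H](O[Si](CC)(CC)CC)C(C)(C)O[Si](CC)(CC)CC | intermediate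
25 | (1R,4Z,9S,11R)-4,11-dimethyl-8-methylidene-11-[(3R)-4-methyl-3,4-bis(triethylsilyloxy)pentyl]bicyclo[7.2.0]undec-4-ene | C=C1CC/C=C(C)\CC[C@@H]2[C@@H]1C[C@@]2(C)CC[C@@H](O[Si](CC)(CC)CC)C(C)(C)O[Si](CC)(CC)CC | intermediate
26 | (3R)-5-[(1R,4Z,9S,11R)-4,11-dimethyl-8-methylidenebicyclo[7.2.0]undec-4-en-11-yl]-2-methylpentane-2,3-diol | C=C1CC/C=C(C)\CC[C@@H]2[C@@H]1C[C@@]2(C)CC[C@@H](O)C(C)(C)O | intermediate
27 | (3R)-1-[(1R,4Z,9S,11R)-4,11-dimethyl-8-methylidenebicyclo[7.2.0]undec-4-en-11-yl]-4-hydroxy-4-methylpentan-3-yl acetate | C=C1CC/C=C(C)\CC[C@@H]2[C@@H]1C[C@@]2(C)CC[C@@H](OC(C)=O)C(C)(C)O | intermediate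
28 | (3R)-1-[(1R,4R,5S,9S,11R)-4,5-epoxy-4,11-dimethyl-8-methylidenebicyclo[7.2.0]undecan-11-yl]-4-hydroxy-4-methylpentan-3-yl acetate (CNP0157071.2; cis-epoxide, trans ring fusion) | C=C1CC[C@@H]2O[C@]2(C)CC[C@@H]2[C@@H]1C[C@@]2(C)CC[C@@H](OC(C)=O)C(C)(C)O | target

Total step count: 19.
Longest linear sequence: 16 steps (steps 1 to 7 and 11 to 19, from compound 1); the enone branch (steps 8 to 10) is three steps.

Steps most likely to fail

Step 7. The hindered tertiary allylic hydroxyl may be acylated too slowly, so that oligomerisation, anhydride exchange or elimination outruns closure of the seven-membered ring. The fallback sets out from compound 7 and comes back at compound 13, and it makes the lactone C–O bond with an alkoxide at the moment the carbinol is created. The primary alcohol of 7 would be oxidised (TEMPO, PhI(OAc)2, aqueous MeCN) through keto aldehyde F1 to keto acid F2. The acid would be esterified with phenol (carbodiimide, DMAP) to phenyl ester F3. Vinylmagnesium bromide 8 (with CeCl3, −78 °C) would then add to the ketone before the aryl ester, giving bromomagnesium alkoxide F4. On warming, this alkoxide should displace phenoxide intramolecularly and give lactone 13.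

Step 11. Hydrogen-atom transfer to the vinyl group may compete with transfer to the methylidene, and the radical addition at C11 may show poor facial selectivity. The fallback sets out from compound 7 (with enone 19) and comes back at compound 20, running the radical step before the vinyl group exists. The same Fe(acac)3/PhSiH3 coupling on 7, which has a single alkene, would give diketone F5, whose C11 epimers could be separated at this early stage. Vinylmagnesium bromide 8 with CeCl3 at −78 °C should add to the unhindered methyl ketone in preference to the ketone flanked by the fully substituted silyloxy carbon, giving diol F6. Oxidation as in step 6 would pass through hydroxy aldehyde F7 to hydroxy acid F8. Lactonisation as in step 7 through mixed anhydride F9 would then give 20.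

Step 19. Oxygen may be delivered to the wrong face of the flexible nine-membered ring (ring bias working against the catalyst), with some attack at the exocyclic alkene as well. The fallback sets out from compound 24 and comes back at compound 28, moving the epoxidation to the ketone stage. There the trisubstituted alkene is the only alkene, the ring has a different conformational preference, and the diastereomeric epoxides can be separated before material is committed. Ketone 24 would be epoxidised (dimethyldioxirane, or the chiral dioxirane of whichever hand proves matched) to epoxy ketone F10. Wittig methylenation (Ph3P=CH2, toluene) would give epoxy alkene F11. Desilylation with Bu4NF would give epoxy diol F12, and selective acetylation as in step 18 would give 28.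

Further compounds
F1 | step 7 | (1S,2R)-3-methylidene-2-(3-oxobutyl)cyclobutane-1-carbaldehyde | CC(=O)CC[C@@H]1[C@@H](C=O)CC1=C
F2 | step 7 | (1S,2R)-3-methylidene-2-(3-oxobutyl)cyclobutane-1-carboxylic acid | CC(=O)CC[C@@H]1[C@@H](C(=O)O)CC1=C
F3 | step 7 | phenyl (1S,2R)-3-methylidene-2-(3-oxobutyl)cyclobutane-1-carboxylate | CC(=O)CC[C@@H]1[C@@H](C(=O)Oc2ccccc2)CC1=C
F4 | step 7 | bromomagnesium alkoxide of phenyl (1S,2R)-2-(3-hydroxy-3-methylpent-4-en-1-yl)-3-methylidenecyclobutane-1-carboxylate | C=CC(C)(O[Mg]Br)CC[C@@H]1[C@@H](C(=O)Oc2ccccc2)CC1=C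
F5 | step 11 | 1-[(1R,2R,3S)-3-(hydroxymethyl)-1-methyl-2-(3-oxobutyl)cyclobutyl]-4-methyl-4-(triethylsilyloxy)pentan-3-one | CC(=O)CC[C@@H]1[C@@H](CO)C[C@@]1(C)CCC(=O)C(C)(C)O[Si](CC)(CC)CC
F6 | step 11 | 1-[(1R,2R,3S)-2-(3-hydroxy-3-methylpent-4-en-1-yl)-3-(hydroxymethyl)-1-methylcyclobutyl]-4-methyl-4-(triethylsilyloxy)pentan-3-one | C=CC(C)(O)CC[C@@H]1[C@@H](CO)C[C@@]1(C)CCC(=O)C(C)(C)O[Si](CC)(CC)CC
F7 | step 11 | (1S,2R,3R)-2-(3-hydroxy-3-methylpent-4-en-1-yl)-3-methyl-3-[4-methyl-3-oxo-4-(triethylsilyloxy)pentyl]cyclobutane-1-carbaldehyde | C=CC(C)(O)CC[C@@H]1[C@@H](C=O)C[C@@]1(C)CCC(=O)C(C)(C)O[Si](CC)(CC)CC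
F8 | step 11 | (1S,2R,3R)-2-(3-hydroxy-3-methylpent-4-en-1-yl)-3-methyl-3-[4-methyl-3-oxo-4-(triethylsilyloxy)pentyl]cyclobutane-1-carboxylic acid | C=CC(C)(O)CC[C@@H]1[C@@H](C(=O)O)C[C@@]1(C)CCC(=O)C(C)(C)O[Si](CC)(CC)CC
F9 | step 11 | mixed anhydride of F8 with 2,4,6-trichlorobenzoic acid | C=CC(C)(O)CC[C@@H]1[C@@H](C(=O)OC(=O)c2c(Cl)cc(Cl)cc2Cl)C[C@@]1(C)CCC(=O)C(C)(C)O[Si](CC)(CC)CC
F10 | step 19 | (1R,4R,5S,9S,11R)-4,5-epoxy-4,11-dimethyl-11-[(3R)-4-methyl-3,4-bis(triethylsilyloxy)pentyl]bicyclo[7.2.0]undecan-8-one | O=C1CC[C@@H]2O[C@]2(C)CC[C@@H]2[C@@H]1C[C@@]2(C)CC[C@@H](O[Si](CC)(CC)CC)C(C)(C)O[Si](CC)(CC)CC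
F11 | step 19 | (1R,4R,5S,9S,11R)-4,5-epoxy-4,11-dimethyl-8-methylidene-11-[(3R)-4-methyl-3,4-bis(triethylsilyloxy)pentyl]bicyclo[7.2.0]undecane | C=C1CC[C@@H]2O[C@]2(C)CC[C@@H]2[C@@H]1C[C@@]2(C)CC[C@@H](O[Si](CC)(CC)CC)C(C)(C)O[Si](CC)(CC)CC
F12 | step 19 | (3R)-5-[(1R,4R,5S,9S,11R)-4,5-epoxy-4,11-dimethyl-8-methylidenebicyclo[7.2.0]undecan-11-yl]-2-methylpentane-2,3-diol | C=C1CC[C@@H]2O[C@]2(C)CC[C@@H]2[C@@H]1C[C@@]2(C)CC[C@@H](O)C(C)(C)O
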